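**Plan**

- Retrosynthesis: the C6 acetate and the C6/C7 oxygens are taken back to a C6 ketone; C11–C12 is cut next (C9–CH2Br unit plus acetoacetate dianion, C16 added by methylation of an enol triflate); last, C7–C8 and C9–C10 are cut together.
- Enabling feature: ring B carries oxygen at C6 para to C9 and a tetrasubstituted C8=C9 alkene (methyl on C8, C11 on C9) next to quaternary C10. This is the pattern left when a 2-siloxydiene (C10=C5–C6(OSi)=C7) adds to a but-2-ynoyl unit (C8, C9, C11).
- Forward: ring A comes from β-cyclocitral, ring B closes in the Diels–Alder step, the side chain is joined at C11 while C6 stays masked as its silyl enol ether, and ring B is oxygenated last.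
- Stereochemistry: C10 from the chiral copper bis(oxazoline) catalyst; C5 by protonation anti to the C10 methyl; C7 by enolate hydroxylation anti to the C10 methyl; C6 by hydride delivery on the α-face; 13Z from an (E)-enol triflate methylated with retention.

Key step: step 5

**Remarks**

- Labdane numbering is used (C11 on C9, C17 = methyl on C8, C18/C19 on C4, C20 on C10). The C15 bicyclic intermediates are named as drimanes with the same ring numbering. α is the face opposite the C10 methyl.
- From compound 10 on, α/β descriptors are used because the CIP descriptor of C10 changes with the C9 substituent; all intermediates keep the 10β-methyl configuration set in step 5.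
- The diene carries a tert-butyldimethylsilyl group so that the C5=C6 enol ether survives until step 11.
- The enantiomer of the ligand in step 5 is chosen as the one that leads to the (10S) adduct. The sense of induction for this new substrate pair has to be established; the two mirror-image ligands are equally available.

**Route**

Step 1
Reactants: 1 β-cyclocitral
Product: 2 1-(2,6,6-trimethylcyclohex-1-en-1-yl)ethan-1-ol (racemic)
Conditions: MeMgBr, Et2O, 0 °C → rt; aq. NH4Cl
Reagents that add atoms: methylmagnesium bromide, C[Mg]Br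
Why: Grignard 1,2-addition to the enal carbonyl, whose β-carbon is fully substituted so that conjugate addition does not compete; the carbinol centre is racemic and is removed in step 2.

Step 2
Reactants: 2 1-(2,6,6-trimethylcyclohex-1-en-1-yl)ethan-1-ol
Product: 3 1-(2,6,6-trimethylcyclohex-1-en-1-yl)ethan-1-one
Conditions: Dess–Martin periodinane, CH2Cl2, 0 °C → rt
Reagents that add atoms: none
Why: Dess–Martin oxidation of the secondary allylic alcohol under neutral conditions should give the methyl ketone without moving the tetrasubstituted alkene.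

Step 3
Reactants: 3 1-(2,6,6-trimethylcyclohex-1-en-1-yl)ethan-1-one
Product: 4 2-[1-(tert-butyldimethylsilyloxy)ethenyl]-1,3,3-trimethylcyclohex-1-ene
Conditions: TBSOTf, Et3N, CH2Cl2, 0 °C
Reagents that add atoms: tert-butyldimethylsilyl triflate, CC(C)(C)[Si](C)(C)OS(=O)(=O)C(F)(F)F
Why: Soft enolisation and O-silylation of a methyl ketone whose other α-carbon is a fully substituted sp2 centre can only proceed towards the methyl group, giving the cross-conjugated 2-siloxydiene.

Step 4
Reactants: 5 but-2-ynoic acid; 6 1,3-oxazolidin-2-one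
Product: 8 3-(but-2-ynoyl)-1,3-oxazolidin-2-one, via but-2-ynoic pivalic anhydride 7 (not isolated)
Conditions: PivCl, Et3N, THF, −20 °C; then 6, LiCl, −20 °C → rt
Reagents that add atoms: none
Why: N-acylation of the oxazolidinone through the pivalic mixed anhydride (LiCl/Et3N variant), in which the nucleophile attacks the unhindered ynoyl carbonyl.

Step 5
Reactants: 4 2-[1-(tert-butyldimethylsilyloxy)ethenyl]-1,3,3-trimethylcyclohex-1-ene; 8 3-(but-2-ynoyl)-1,3-oxazolidin-2-one
Product: 9 3-[(10S)-6-(tert-butyldimethylsilyloxy)drima-5,8-dien-11-oyl]-1,3-oxazolidin-2-one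
Conditions: Cu(OTf)2 (10 mol %), C2-symmetric 2,2′-(propane-2,2-diyl)bis(4-tert-butyl-4,5-dihydrooxazole) (11 mol %, using the enantiomer that gives (10S)-9), 4 Å MS, CH2Cl2, −20 °C → rt
Reagents that add atoms: none
Why: Proposed new method: two-point binding of the imide to the cationic copper centre lowers the LUMO of the alkyne π-bond conjugated with the carbonyl, so bond formation should begin between the diene CH2 terminus (C7) and the methyl-bearing alkyne carbon (C8) and end at the congested C9–C10 bond, as an asynchronous [4+2] cycloaddition or, at its stepwise limit, a Mukaiyama–Michael addition followed by collapse of the copper allenoate onto C10 of the silyloxyallyl cation. The closest known reaction types are thermal Diels–Alder additions of 1-vinyl-2,6,6-trimethylcyclohexene to acetylenic esters and Cu(OTf)2–bis(oxazoline)-catalysed cycloadditions of alkenoyl oxazolidinones; the pairing of a tetrasubstituted siloxydiene terminus with an ynoyl imide under such catalysis is not yet shown. Ring B closes as a six-membered carbocycle in an intermolecular [4+2] mode (6-endo-trig at C10 in the stepwise limit), the alkyne leaving the C8=C9 alkene and the diene leaving the C5=C6 silyl enol ether. C10 is the only new stereocentre and is set by the C2-symmetric ligand, whose tert-butyl groups leave two quadrants of the square-planar chelate open for the bulky body of the diene; both open quadrants expose the same face of the C10 terminus. The step needs para regiochemistry (acyl carbon C11 on C9, 1,4 to the C6 oxygen), which the 2-siloxy group secures by making C7 the nucleophilic terminus, and it needs the enol ether to survive the Lewis acid, for which the tert-butyldimethylsilyl group and molecular sieves are chosen.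

Step 6
Reactants: 9 3-[(10S)-6-(tert-butyldimethylsilyloxy)drima-5,8-dien-11-oyl]-1,3-oxazolidin-2-one
Product: 10 6-(tert-butyldimethylsilyloxy)drima-5,8-dien-11-ol (10β-methyl)
Conditions: LiBH4, MeOH (1 equiv), THF, 0 °C
Reagents that add atoms: none
Why: Reductive cleavage of an N-acyloxazolidinone with LiBH4 should give the primary allylic alcohol, the silyl enol ether and the tetrasubstituted alkene being inert to borohydride.

Step 7
Reactants: 10 6-(tert-butyldimethylsilyloxy)drima-5,8-dien-11-ol
Product: 11 11-bromo-6-(tert-butyldimethylsilyloxy)drima-5,8-diene (10β-methyl)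
Conditions: CBr4, PPh3, 2,6-lutidine (cat.), CH2Cl2, −20 → 0 °C; used crude
Reagents that add atoms: carbon tetrabromide, BrC(Br)(Br)Br
Why: Appel bromination of the primary allylic alcohol runs under neutral, buffered conditions that spare the acid-labile enol ether, and allylic transposition is blocked by the fully substituted C8.

Step 8
Reactants: 11 11-bromo-6-(tert-butyldimethylsilyloxy)drima-5,8-diene; 12 methyl acetoacetate
Product: 14 methyl 6-(tert-butyldimethylsilyloxy)-13-oxo-16-norlabda-5,8-dien-15-oate (10β-methyl), via acetoacetate dianion 13 (not isolated)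
Conditions: 12 (3 equiv), NaH, THF, 0 °C; n-BuLi, 0 °C; then 11, 0 °C → rt; aq. NH4Cl
Reagents that add atoms: none
Why: Weiler dianion alkylation, in which the terminal carbanion of the acetoacetate dianion displaces the primary allylic bromide by SN2, forms C11–C12 and brings in C12–C15 in one operation.

Step 9
Reactants: 14 methyl 6-(tert-butyldimethylsilyloxy)-13-oxo-16-norlabda-5,8-dien-15-oate
Product: 15 methyl (13E)-6-(tert-butyldimethylsilyloxy)-13-(trifluoromethylsulfonyloxy)-16-norlabda-5,8,13-trien-15-oate
Conditions: Tf2O, 25 % aq. Me4NOH, toluene, 5 °C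
Reagents that add atoms: triflic anhydride, O=S(=O)(OS(=O)(=O)C(F)(F)F)C(F)(F)F
Why: Enol triflation of a β-keto ester under biphasic conditions with a non-coordinating ammonium counter-ion traps the open, non-chelated enolate as the (E)-enol triflate, which places C12 cis to the ester as the target requires.

Step 10
Reactants: 15 methyl (13E)-6-(tert-butyldimethylsilyloxy)-13-(trifluoromethylsulfonyloxy)-16-norlabda-5,8,13-trien-15-oate
Product: 16 methyl (13Z)-6-(tert-butyldimethylsilyloxy)labda-5,8,13-trien-15-oate
Conditions: MeMgBr, Fe(acac)3 (5 mol %), THF/NMP, −30 °C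
Reagents that add atoms: methylmagnesium bromide, C[Mg]Br
Why: Iron-catalysed cross-coupling of an enol triflate with a Grignard reagent (Kochi–Fürstner type) replaces the triflate by methyl (C16) with retention of alkene geometry and faster than addition to the ester, giving the (13Z)-enoate.

Step 11
Reactants: 16 methyl (13Z)-6-(tert-butyldimethylsilyloxy)labda-5,8,13-trien-15-oate
Product: 17 methyl (13Z)-6-oxo-5α-labda-8,13-dien-15-oate (5α-H, 10β-methyl)
Conditions: Bu4NF, AcOH (1:1.2), THF, −20 → 0 °C; used without delay
Reagents that add atoms: none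
Why: Fluoride cleavage of the silyl enol ether under acetic acid buffering releases the enol, which should be protonated at C5 on the α-face, anti to the C10 methyl, to give the trans-fused 6-ketone (also the more stable ring fusion) while the cold buffered medium keeps the C8=C9 alkene out of conjugation.

Step 12
Reactants: 17 methyl (13Z)-6-oxo-5α-labda-8,13-dien-15-oate
Product: 19 methyl (13Z)-7α-hydroxy-6-oxo-5α-labda-8,13-dien-15-oate, via potassium dienolate 18 (not isolated)
Conditions: KN(SiMe3)2 (1.1 equiv), THF, −78 °C; then 2-(phenylsulfonyl)-3-phenyloxaziridine, −78 °C; AcOH quench at −78 °C; used crude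
Reagents that add atoms: 2-(phenylsulfonyl)-3-phenyloxaziridine, O=S(=O)(c1ccccc1)N1OC1c1ccccc1
Why: Davis oxidation of a kinetic enolate: the base should remove the doubly activated (α-keto and allylic) C7 proton rather than the hindered tertiary C5 proton, and the oxaziridine should transfer oxygen to C7 along the axial trajectory on the α-face, anti to the C10 and 4β methyl groups, setting 7α-OH.

Step 13
Reactants: 19 methyl (13Z)-7α-hydroxy-6-oxo-5α-labda-8,13-dien-15-oate
Product: 20 (13Z)-labda-8,13-diene-6β,7α,15-triol
Conditions: LiAlH4, Et2O, −40 → 0 °C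
Reagents that add atoms: none
Why: Hydride reduction with LiAlH4 takes the β,β-disubstituted enoate to the allylic alcohol by 1,2-reduction and the C6 ketone to the 6β-alcohol, since the β-face is closed by the syn-axial 4β and 10β methyl groups and the 7α-alkoxyaluminate delivers hydride on its own face, leaving the 6,7-diol trans-diaxial.

Step 14
Reactants: 20 (13Z)-labda-8,13-diene-6β,7α,15-triol
Product: 21 (13Z)-7α,15-bis(triethylsilyloxy)labda-8,13-dien-6β-ol
Conditions: Et3SiCl (2.4 equiv), imidazole, DMF, 0 °C → rt
Reagents that add atoms: chlorotriethylsilane, CC[Si](CC)(CC)Cl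
Why: Chemoselective silylation, in which the primary allylic and the secondary allylic 7α hydroxyls should react while the axial 6β hydroxyl, flanked by two syn-axial methyl groups, stays free.

Step 15
Reactants: 21 (13Z)-7α,15-bis(triethylsilyloxy)labda-8,13-dien-6β-ol
Product: 22 (13Z)-6β-acetoxy-7α,15-bis(triethylsilyloxy)labda-8,13-diene
Conditions: Ac2O, DMAP, pyridine, 50 °C
Reagents that add atoms: acetic anhydride, CC(=O)OC(C)=O
Why: DMAP-catalysed acylation at raised temperature should esterify the hindered 6β hydroxyl, the only free one, and the trans-diaxial 7α silyl ether cannot migrate to it.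

Step 16
Reactants: 22 (13Z)-6β-acetoxy-7α,15-bis(triethylsilyloxy)labda-8,13-diene
Product: 23 (5S,6S,7S,10S,13Z)-6-acetoxylabda-8,13-diene-7,15-diol (6β-acetoxy, 7α-hydroxy; the target)
Conditions: HF·pyridine, pyridine, THF, 0 °C → rt
Reagents that add atoms: none
Why: Buffered fluoride desilylation should remove both triethylsilyl ethers without cleaving the acetate or ionising the allylic 7α-alcohol, and acetyl migration to O7 is excluded by the trans-diaxial geometry.

**Compound list**

1 | β-cyclocitral | CC1=C(C=O)C(C)(C)CCC1 | starting material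
2 | 1-(2,6,6-trimethylcyclohex-1-en-1-yl)ethan-1-ol (racemic) | CC(O)C1=C(C)CCCC1(C)C | intermediate
3 | 1-(2,6,6-trimethylcyclohex-1-en-1-yl)ethan-1-one | CC(=O)C1=C(C)CCCC1(C)C | intermediate
4 | 2-[1-(tert-butyldimethylsilyloxy)ethenyl]-1,3,3-trimethylcyclohex-1-ene | C=C(O[Si](C)(C)C(C)(C)C)C1=C(C)CCCC1(C)C | intermediate
5 | but-2-ynoic acid | CC#CC(=O)O | starting material
6 | 1,3-oxazolidin-2-one | O=C1NCCO1 | starting material
7 | but-2-ynoic pivalic anhydride | CC#CC(=O)OC(=O)C(C)(C)C | intermediate
8 | 3-(but-2-ynoyl)-1,3-oxazolidin-2-one | CC#CC(=O)N1CCOC1=O | intermediate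
9 | 3-[(10S)-6-(tert-butyldimethylsilyloxy)drima-5,8-dien-11-oyl]-1,3-oxazolidin-2-one | CC1=C(C(=O)N2CCOC2=O)[C@@]3(C)CCCC(C)(C)C3=C(O[Si](C)(C)C(C)(C)C)C1 | intermediate
10 | 6-(tert-butyldimethylsilyloxy)drima-5,8-dien-11-ol (10β-methyl) | CC1=C(CO)[C@@]3(C)CCCC(C)(C)C3=C(O[Si](C)(C)C(C)(C)C)C1 | intermediate
11 | 11-bromo-6-(tert-butyldimethylsilyloxy)drima-5,8-diene (10β-methyl) | CC1=C(CBr)[C@@]3(C)CCCC(C)(C)C3=C(O[Si](C)(C)C(C)(C)C)C1 | intermediate
12 | methyl acetoacetate | CC(=O)CC(=O)OC | starting material
13 | methyl acetoacetate dianion (sodium lithium salt) | [CH2-]C(=O)[CH-]C(=O)OC.[Na+].[Li+] | intermediate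
14 | methyl 6-(tert-butyldimethylsilyloxy)-13-oxo-16-norlabda-5,8-dien-15-oate (10β-methyl) | CC1=C(CCC(=O)CC(=O)OC)[C@@]3(C)CCCC(C)(C)C3=C(O[Si](C)(C)C(C)(C)C)C1 | intermediate
15 | methyl (13E)-6-(tert-butyldimethylsilyloxy)-13-(trifluoromethylsulfonyloxy)-16-norlabda-5,8,13-trien-15-oate | CC1=C(CC/C(OS(=O)(=O)C(F)(F)F)=C\C(=O)OC)[C@@]3(C)CCCC(C)(C)C3=C(O[Si](C)(C)C(C)(C)C)C1 | intermediate
16 | methyl (13Z)-6-(tert-butyldimethylsilyloxy)labda-5,8,13-trien-15-oate | CC1=C(CC/C(C)=C\C(=O)OC)[C@@]3(C)CCCC(C)(C)C3=C(O[Si](C)(C)C(C)(C)C)C1 | intermediate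
17 | methyl (13Z)-6-oxo-5α-labda-8,13-dien-15-oate | O=C1CC(C)=C(CC/C(C)=C\C(=O)OC)[C@@]2(C)CCCC(C)(C)[C@H]12 | intermediate
18 | potassium 6,8-dienolate of 17 | [K+].[O-]C1=CC(C)=C(CC/C(C)=C\C(=O)OC)[C@@]2(C)CCCC(C)(C)[C@H]12 | intermediate
19 | methyl (13Z)-7α-hydroxy-6-oxo-5α-labda-8,13-dien-15-oate | O=C1[C@@H](O)C(C)=C(CC/C(C)=C\C(=O)OC)[C@@]2(C)CCCC(C)(C)[C@H]12 | intermediate
20 | (13Z)-labda-8,13-diene-6β,7α,15-triol | O[C@@H]1[C@@H](O)C(C)=C(CC/C(C)=C\CO)[C@@]2(C)CCCC(C)(C)[C@H]12 | intermediate
21 | (13Z)-7α,15-bis(triethylsilyloxy)labda-8,13-dien-6β-ol | O[C@@H]1[C@@H](O[Si](CC)(CC)CC)C(C)=C(CC/C(C)=C\CO[Si](CC)(CC)CC)[C@@]2(C)CCCC(C)(C)[C@H]12 | intermediate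
22 | (13Z)-6β-acetoxy-7α,15-bis(triethylsilyloxy)labda-8,13-diene | CC(=O)O[C@@H]1[C@@H](O[Si](CC)(CC)CC)C(C)=C(CC/C(C)=C\CO[Si](CC)(CC)CC)[C@@]2(C)CCCC(C)(C)[C@H]12 | intermediate
23 | (5S,6S,7S,10S,13Z)-6-acetoxylabda-8,13-diene-7,15-diol | CC(=O)O[C@@H]1[C@@H](O)C(C)=C(CC/C(C)=C\CO)[C@@]2(C)CCCC(C)(C)[C@H]12 | target

**Step count and risks**

Total: 16 steps. Longest linear sequence: 15 steps (steps 1–3 and 5–16 from β-cyclocitral); step 4 is the one-step side branch.

Steps most likely to fail:

1. Step 5 (proposed new method). The cycloaddition may stall at the congested C9–C10 bond, stop at the open-chain Michael stage with loss of the silyl group, or proceed with poor facial selectivity at C10. The fallback sets out from diene 4 and uses known chemistry. Heating 4 with commercial methyl but-2-ynoate (toluene, sealed tube, about 140 °C, BHT), a thermal Diels–Alder reaction of the acetylenic-ester type, should give racemic methyl 6-(tert-butyldimethylsilyloxy)drima-5,8-dien-11-oate F1 with the same para regiochemistry. LiAlH4 reduction would give racemic 6-(tert-butyldimethylsilyloxy)drima-5,8-dien-11-ol F2. Esterification with (S)-O-methylmandelic acid (DCC, DMAP) and chromatographic separation would give the 10β-methyl (S)-O-methylmandelate F3, leaving the 10α-methyl diastereomer F4 to be discarded. Cleavage of F3 with iBu2AlH at −78 °C returns to the route at 10.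

2. Step 12. Under the basic conditions the C8=C9 double bond may move into conjugation with the C6 carbonyl, the sulfonimine by-product may add to the enolate, or the acyloin may isomerise towards a diosphenol. The fallback sets out from 17 and replaces enolate oxygenation by a Rubottom oxidation. In-situ trapping with LiN(iPr)2/Me3SiCl (THF, −78 °C) would give methyl (13Z)-6-(trimethylsilyloxy)-5α-labda-6,8,13-trien-15-oate F5. Dimethyldioxirane (acetone/CH2Cl2, −78 °C) should epoxidise only the electron-rich C6=C7 enol ether on the α-face and give, after silyl migration, methyl (13Z)-6-oxo-7α-(trimethylsilyloxy)-5α-labda-8,13-dien-15-oate F6. Brief treatment with HF·pyridine returns to the route at 19.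

3. Step 6. The exocyclic acyl carbon lies between the C8 methyl and quaternary C10, so hydride may instead attack the ring carbonyl of the oxazolidinone and open it. The fallback sets out from 9. Hydroperoxide cleavage (LiOH, H2O2, THF/H2O, 0 °C), which is selective for the exocyclic acyl group even when it is hindered, would give 6-(tert-butyldimethylsilyloxy)drima-5,8-dien-11-oic acid F7 (10β-methyl). LiAlH4 (Et2O, 0 °C) then reduces the acid and returns to the route at 10.

**Further compounds**

F1 | step 5 | methyl 6-(tert-butyldimethylsilyloxy)drima-5,8-dien-11-oate (racemic) | CC1=C(C(=O)OC)C2(C)CCCC(C)(C)C2=C(O[Si](C)(C)C(C)(C)C)C1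
F2 | step 5 | 6-(tert-butyldimethylsilyloxy)drima-5,8-dien-11-ol (racemic) | CC1=C(CO)C2(C)CCCC(C)(C)C2=C(O[Si](C)(C)C(C)(C)C)C1
F3 | step 5 | 6-(tert-butyldimethylsilyloxy)drima-5,8-dien-11-yl (S)-2-methoxy-2-phenylacetate, 10β-methyl diastereomer | CC1=C(COC(=O)[C@@H](OC)c2ccccc2)[C@@]3(C)CCCC(C)(C)C3=C(O[Si](C)(C)C(C)(C)C)C1
F4 | step 5 | 6-(tert-butyldimethylsilyloxy)drima-5,8-dien-11-yl (S)-2-methoxy-2-phenylacetate, 10α-methyl diastereomer | CC1=C(COC(=O)[C@@H](OC)c2ccccc2)[C@]3(C)CCCC(C)(C)C3=C(O[Si](C)(C)C(C)(C)C)C1
F5 | step 12 | methyl (13Z)-6-(trimethylsilyloxy)-5α-labda-6,8,13-trien-15-oate | C[Si](C)(C)OC1=CC(C)=C(CC/C(C)=C\C(=O)OC)[C@@]2(C)CCCC(C)(C)[C@H]12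
F6 | step 12 | methyl (13Z)-6-oxo-7α-(trimethylsilyloxy)-5α-labda-8,13-dien-15-oate | O=C1[C@@H](O[Si](C)(C)C)C(C)=C(CC/C(C)=C\C(=O)OC)[C@@]2(C)CCCC(C)(C)[C@H]12
F7 | step 6 | 6-(tert-butyldimethylsilyloxy)drima-5,8-dien-11-oic acid (10β-methyl) | CC1=C(C(=O)O)[C@@]3(C)CCCC(C)(C)C3=C(O[Si](C)(C)C(C)(C)C)C1
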